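**Retrosynthetic overview**

1. Core locants: C1 bridgehead C–OH, C2/C3 epoxide, C4 CH–OMe, C5 bridgehead CH, C6 CH–OH, C7 CH–N, C8 CH2, C9 C=O; ring A = C1, C8, C7, C6, C5, C9; ring B = C1, C2, C3, C4, C5, C9. The last operations are N-acylation and an O1–H-directed exo epoxidation of C2=C3.
2. Key disconnection: C4–C5, an intramolecular aldol addition that closes ring B onto a finished ring A. The enabling feature is the bridging C9 ketone: its only enolisable α-carbon is C5 (C1 is quaternary), C4 carries oxygen β to C9 inside ring B, and O1, O9 and O4 lie on one face, so one metal ion can hold all three.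
3. The aldehyde partner is a (Z)-enal on C1, stored as a spiro lactol with O1. It comes from acetylide addition to the C1 ketone of a 2-methoxy enone (C9 masked as its methyl enol ether), then Lindlar reduction.
4. Ring A with the cis C6–O/C7–N pair comes from a catalytic asymmetric Diels–Alder reaction and a Curtius rearrangement, which gives a cis-fused oxazolidinone that shields one face for the C1 addition.
5. Ring order: ring A (Diels–Alder) → oxazolidinone (temporary) → spiro lactol (temporary) → ring B (aldol) → epoxide.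

Key step: step 9

Remark (assumption): the sense of induction in step 1 is taken from the accepted square-planar model for [Cu((S,S)-t-Bu-box)](SbF6)2 with acryloyl imides; if the (1R,2S) adduct were to form, the (R,R)-ligand would be used. The commercial E/Z mixture of diene 2 can be used, since only the E isomer reacts at a useful rate.

Locant key: in the benzoxazolone intermediates C3a, C7a, C7, C6, C5 and C4 become C7, C6, C5, C9, C1 and C8 of the core.

**Route**

Step 1
Reactants: 1 3-acryloyl-1,3-oxazolidin-2-one; 2 (1E)-buta-1,3-dien-1-yl acetate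
Product: 3 3-{[(1S,2R)-2-(acetyloxy)cyclohex-3-en-1-yl]carbonyl}-1,3-oxazolidin-2-one
Conditions: [Cu((S,S)-t-Bu-box)](SbF6)2 (5 mol%), CH2Cl2, 0 °C to rt
Reagents that add atoms: none
Why: Catalytic enantioselective Diels–Alder reaction in which the chelated acrylimide is attacked on one face by the E-diene in an endo, "ortho" mode, which should set the acetoxy-bearing and the carbonyl-bearing carbons cis as (1S,2R).

Step 2
Reactants: 3
Product: 5 (1S,2R)-2-hydroxycyclohex-3-ene-1-carboxylic acid, via peroxy acid 4 (not isolated)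
Conditions: LiOH, 30% H2O2, THF/H2O, 0 °C to rt; Na2SO3; HCl to pH 2
Reagents that add atoms: hydrogen peroxide (as LiOOH), OO
Why: Hydroperoxide cleavage of the N-acyl oxazolidinone at the exocyclic carbonyl with concurrent acetate saponification touches no stereocentre, and the weakly basic nucleophile is chosen to avoid β-elimination of the C2 oxygen.

Step 3
Reactants: 5
Product: 8 (3aS,7aR)-3a,4,5,7a-tetrahydro-1,3-benzoxazol-2(3H)-one, via acyl azide 6 (not isolated), via isocyanate 7 (not isolated)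
Conditions: (PhO)2P(O)N3, Et3N, toluene, rt then 85 °C
Reagents that add atoms: diphenylphosphoryl azide, [N-]=[N+]=NP(=O)(Oc1ccccc1)Oc1ccccc1
Why: Curtius rearrangement with retention at the migrating carbon, followed by capture of the isocyanate by the cis β-hydroxyl, should give the cis-fused oxazolidinone and so fix C3a–N cis to C7a–O.

Step 4
Reactants: 8
Product: 9 (3aS,7aR)-3a,4-dihydro-1,3-benzoxazole-2,5(3H,7aH)-dione
Conditions: CrO3, 3,5-dimethylpyrazole, CH2Cl2, −20 °C
Reagents that add atoms: chromium trioxide, O=[Cr](=O)=O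
Why: Allylic C–H oxidation of the only allylic methylene (C5; the other allylic position, C7a, is a tertiary C–H deactivated by the carbamate oxygen) should give the enone without touching the stereocentres.

Step 5
Reactants: 9
Product: 10 (3aS,6R,7R,7aS)-6,7-epoxyhexahydro-1,3-benzoxazole-2,5-dione
Conditions: 30% H2O2, NaOH (1.2 equiv), MeOH, −10 °C; NH4Cl
Reagents that add atoms: hydrogen peroxide, OO
Why: Weitz–Scheffer nucleophilic epoxidation in which hydroperoxide should add anti to the adjacent C7a–O bond, the N–H being kept deprotonated so that the carbamate nitrogen cannot leave in a retro-aza-Michael reaction.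

Step 6
Reactants: 10
Product: 11 (3aS,7aR)-6-methoxy-3a,4-dihydro-1,3-benzoxazole-2,5(3H,7aH)-dione
Conditions: NaOMe (2.5 equiv), MeOH, 0 °C to rt; NH4Cl
Reagents that add atoms: sodium methoxide, C[O-].[Na+]
Why: Methoxide should open the α,β-epoxy ketone at the α-carbon C6 and the C7 hydroxyl is then lost by E1cB dehydration (the known route from epoxy ketones to 2-alkoxy enones), which places the enol ether on the C6=C7 side and erases both epoxide stereocentres.

Step 7
Reactants: 11; 12 3,3-diethoxyprop-1-yne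
Product: 14 (3aS,5S,7aR)-5-(3,3-diethoxyprop-1-yn-1-yl)-5-hydroxyhexahydro-1,3-benzoxazole-2,6-dione, via enol ether carbinol 13 (not isolated)
Conditions: 12 (3 equiv), n-BuLi, THF, −78 °C; CeCl3; then 11, −78 °C; then 1 M HCl, THF, 0 °C, 10 min
Reagents that add atoms: water, O
Why: 1,2-Addition of a cerium acetylide (low basicity, no conjugate addition) to the C5 ketone from the face anti to the cis-fused oxazolidinone should set C5 with the hydroxyl cis to N and O, and brief aqueous acid then hydrolyses the methyl enol ether, which is far more labile than the propargylic acetal, to the α-ketol.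

Step 8
Reactants: 14
Product: 16 (3aS,5S,7aR)-5'-hydroxy-3a,4,7,7a-tetrahydro-3H,5'H-spiro[1,3-benzoxazole-5,2'-furan]-2,6-dione (spiro lactol; both C5' epimers), via Z-alkenyl acetal 15 (not isolated)
Conditions: H2 (1 atm), Lindlar catalyst (Pd/CaCO3, Pb(OAc)2), quinoline, EtOAc, rt; filter; then 1 M HCl, THF/H2O, rt
Reagents that add atoms: water, O
Why: Lindlar semi-hydrogenation gives the Z-alkene by syn delivery of hydrogen, and hydrolysis of the now allylic acetal is trapped by the tertiary hydroxyl as a five-membered lactol, which stores the Z-enal and cannot aromatise to a furan because the spiro carbon is quaternary.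

Step 9
Reactants: 16
Product: 18 (1S,4R,5R,6R,7S)-7-amino-1,4,6-trihydroxybicyclo[3.3.1]non-2-en-9-one 6-O,7-N-cyclic carbamate, via open Z-enal 17 (not isolated)
Conditions: LiHMDS (3.3 equiv), THF, −78 to −40 °C; NH4Cl
Reagents that add atoms: none
Why: LiHMDS first removes the carbamate N–H and the lactol O–H, the lactolate opens to the (Z)-enal 17 with a C1 alkoxide, and the third equivalent forms the C9 enolate, which can only form toward C5 because C1 is quaternary; the enolate carbon C5 then adds to the aldehyde carbon C4. The closest known reaction type is the base-mediated intramolecular aldol addition of a cyclohexanone onto a tethered aldehyde released from a lactol, the classical entry to bicyclo[3.3.1]nonan-9-ones. Ring B closes in a 6-(enolendo)-exo-trig mode. C5 is set by the tether, since the axial enal arm on C1 can reach only the enolate face anti to the C6–O bond, and C4 is set by a closed lithium-bridged transition state in which the aldehyde oxygen is bound to the metal on O9 (and on the neighbouring O1 alkoxide), so that O4 should end gauche to C9 on the exo face, cis to O1; the chelated aldolate is also the more stable epimer should the addition be reversible. The step needs aldol addition to win over β-elimination of the C6 carbamate oxygen, which the deprotonated carbamate (the leaving group would be a dianion) and the low temperature secure, and it needs the Z-geometry to survive, which the absence of a γ-hydrogen at C1 secures.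

Step 10
Reactants: 18
Product: 19 (1S,4R,5R,6R,7S)-7-amino-1,6-dihydroxy-4-methoxybicyclo[3.3.1]non-2-en-9-one 6-O,7-N-cyclic carbamate
Conditions: TMSCHN2 (2 equiv), 42% aq. HBF4 (cat.), CH2Cl2, 0 °C
Reagents that add atoms: trimethylsilyldiazomethane, C[Si](C)(C)C=[N+]=[N-]
Why: Acid-catalysed O-methylation with a diazoalkane uses no base, so retro-aldol cleavage is avoided and the carbamate N–H is left alone, and it should methylate the secondary C4 hydroxyl in preference to the hindered, hydrogen-bonded tertiary C1 hydroxyl.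

Step 11
Reactants: 19
Product: 21 tert-butyl N-[(1S,4R,5S,6R,7S)-1,6-dihydroxy-4-methoxy-9-oxobicyclo[3.3.1]non-2-en-7-yl]carbamate, via N-Boc oxazolidinone 20 (not isolated)
Conditions: Boc2O, DMAP, Et3N, MeCN, rt; then Cs2CO3 (0.3 equiv), MeOH, rt
Reagents that add atoms: di-tert-butyl dicarbonate, CC(C)(C)OC(=O)OC(=O)OC(C)(C)C
Why: N-acylation of the oxazolidinone activates its ring carbonyl and carbonate-catalysed methanolysis then opens it to the N-Boc amino alcohol (the known two-stage oxazolidinone cleavage), while the β-alkoxy and β-hydroxy ketone units cannot eliminate or undergo retro-aldol cleavage because C5 is a bridgehead.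

Step 12
Reactants: 21; 22 (2E)-dodec-2-enoic acid
Product: 24 (2E)-N-[(1S,4R,5S,6R,7S)-1,6-dihydroxy-4-methoxy-9-oxobicyclo[3.3.1]non-2-en-7-yl]dodec-2-enamide, via amine trifluoroacetate 23 (not isolated)
Conditions: TFA/CH2Cl2 (1:4), 0 °C; evaporate; then 22, EDC·HCl, HOBt, i-Pr2NEt, DMF, 0 °C to rt
Reagents that add atoms: none
Why: Acidolysis of the Boc group followed by carbodiimide/HOBt amide coupling should acylate the primary amine selectively over the secondary and tertiary hydroxyls, and it is placed before the epoxidation so that no epoxide is exposed to acid.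

Step 13
Reactants: 24
Product: 25 (2E)-N-[(1S,2S,3S,4S,5S,6R,7S)-2,3-epoxy-1,6-dihydroxy-4-methoxy-9-oxobicyclo[3.3.1]nonan-7-yl]dodec-2-enamide (target)
Conditions: VO(acac)2 (5 mol%), t-BuOOH (in decane, 1.5 equiv), CH2Cl2, 0 °C to rt
Reagents that add atoms: tert-butyl hydroperoxide, CC(C)(C)OO
Why: Hydroxyl-directed epoxidation in which vanadium bound to the tertiary allylic O1 delivers oxygen to the C2=C3 face syn to O1, which is also the exo face away from ring A, so both epoxide centres are set by the substrate and the electron-poor enamide alkene is left untouched.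

**Compound list**

1 | 3-acryloyl-1,3-oxazolidin-2-one | C=CC(=O)N1CCOC1=O | starting material
2 | (1E)-buta-1,3-dien-1-yl acetate | CC(=O)O/C=C/C=C | starting material
3 | 3-{[(1S,2R)-2-(acetyloxy)cyclohex-3-en-1-yl]carbonyl}-1,3-oxazolidin-2-one | O=C(N1CCOC1=O)[C@H]2CCC=C[C@H]2OC(C)=O | intermediate
4 | (1S,2R)-2-(acetyloxy)cyclohex-3-ene-1-carboperoxoic acid (lithium salt in the flask) | OOC(=O)[C@H]1CCC=C[C@H]1OC(C)=O | intermediate
5 | (1S,2R)-2-hydroxycyclohex-3-ene-1-carboxylic acid | OC(=O)[C@H]1CCC=C[C@H]1O | intermediate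
6 | (1S,2R)-2-hydroxycyclohex-3-ene-1-carbonyl azide | [N-]=[N+]=NC(=O)[C@H]1CCC=C[C@H]1O | intermediate
7 | (1R,6S)-6-isocyanatocyclohex-2-en-1-ol | O=C=N[C@H]1CCC=C[C@H]1O | intermediate
8 | (3aS,7aR)-3a,4,5,7a-tetrahydro-1,3-benzoxazol-2(3H)-one | N1[C@H]2CCC=C[C@H]2OC1=O | intermediate
9 | (3aS,7aR)-3a,4-dihydro-1,3-benzoxazole-2,5(3H,7aH)-dione | N1[C@H]2CC(=O)C=C[C@H]2OC1=O | intermediate
10 | (3aS,6R,7R,7aS)-6,7-epoxyhexahydro-1,3-benzoxazole-2,5-dione (epoxide anti to the ring-fusion N and O) | N1[C@H]2CC(=O)[C@@H]3O[C@@H]3[C@H]2OC1=O | intermediate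
11 | (3aS,7aR)-6-methoxy-3a,4-dihydro-1,3-benzoxazole-2,5(3H,7aH)-dione | N1[C@H]2CC(=O)C(OC)=C[C@H]2OC1=O | intermediate
12 | 3,3-diethoxyprop-1-yne | C#CC(OCC)OCC | starting material
13 | (3aS,5S,7aR)-5-(3,3-diethoxyprop-1-yn-1-yl)-5-hydroxy-6-methoxy-3a,4,5,7a-tetrahydro-1,3-benzoxazol-2(3H)-one (alkoxide in the flask) | N1[C@H]2C[C@](O)(C#CC(OCC)OCC)C(OC)=C[C@H]2OC1=O | intermediate
14 | (3aS,5S,7aR)-5-(3,3-diethoxyprop-1-yn-1-yl)-5-hydroxyhexahydro-1,3-benzoxazole-2,6-dione | N1[C@H]2C[C@](O)(C#CC(OCC)OCC)C(=O)C[C@H]2OC1=O | intermediate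
15 | (3aS,5S,7aR)-5-[(1Z)-3,3-diethoxyprop-1-en-1-yl]-5-hydroxyhexahydro-1,3-benzoxazole-2,6-dione | N1[C@H]2C[C@](O)(/C=C\C(OCC)OCC)C(=O)C[C@H]2OC1=O | intermediate
16 | (3aS,5S,7aR)-5'-hydroxy-3a,4,7,7a-tetrahydro-3H,5'H-spiro[1,3-benzoxazole-5,2'-furan]-2,6-dione (both C5' epimers; that centre is left unspecified) | N1[C@H]2C[C@@]3(OC(O)C=C3)C(=O)C[C@H]2OC1=O | intermediate
17 | (2Z)-3-[(3aS,5S,7aR)-5-hydroxy-2,6-dioxooctahydro-1,3-benzoxazol-5-yl]prop-2-enal (lithium salts in the flask) | N1[C@H]2C[C@](O)(/C=C\C=O)C(=O)C[C@H]2OC1=O | intermediate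
18 | (1S,4R,5R,6R,7S)-7-amino-1,4,6-trihydroxybicyclo[3.3.1]non-2-en-9-one 6-O,7-N-cyclic carbamate | N1[C@H]2C[C@@]3(O)C(=O)[C@@H]([C@H]2OC1=O)[C@H](O)C=C3 | intermediate
19 | (1S,4R,5R,6R,7S)-7-amino-1,6-dihydroxy-4-methoxybicyclo[3.3.1]non-2-en-9-one 6-O,7-N-cyclic carbamate | N1[C@H]2C[C@@]3(O)C(=O)[C@@H]([C@H]2OC1=O)[C@H](OC)C=C3 | intermediate
20 | N-(tert-butoxycarbonyl) derivative of 19 (Boc on the oxazolidinone nitrogen) | CC(C)(C)OC(=O)N1[C@H]2C[C@@]3(O)C(=O)[C@@H]([C@H]2OC1=O)[C@H](OC)C=C3 | intermediate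
21 | tert-butyl N-[(1S,4R,5S,6R,7S)-1,6-dihydroxy-4-methoxy-9-oxobicyclo[3.3.1]non-2-en-7-yl]carbamate | CC(C)(C)OC(=O)N[C@H]1C[C@@]2(O)C(=O)[C@@H]([C@H]1O)[C@H](OC)C=C2 | intermediate
22 | (2E)-dodec-2-enoic acid | CCCCCCCCC/C=C/C(=O)O | starting material
23 | (1S,4R,5S,6R,7S)-7-amino-1,6-dihydroxy-4-methoxybicyclo[3.3.1]non-2-en-9-one (trifluoroacetate salt in the flask) | N[C@H]1C[C@@]2(O)C(=O)[C@@H]([C@H]1O)[C@H](OC)C=C2 | intermediate
24 | (2E)-N-[(1S,4R,5S,6R,7S)-1,6-dihydroxy-4-methoxy-9-oxobicyclo[3.3.1]non-2-en-7-yl]dodec-2-enamide | CCCCCCCCC/C=C/C(=O)N[C@H]1C[C@@]2(O)C(=O)[C@@H]([C@H]1O)[C@H](OC)C=C2 | intermediate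
25 | (2E)-N-[(1S,2S,3S,4S,5S,6R,7S)-2,3-epoxy-1,6-dihydroxy-4-methoxy-9-oxobicyclo[3.3.1]nonan-7-yl]dodec-2-enamide | CCCCCCCCC/C=C/C(=O)N[C@H]1C[C@@]2(O)C(=O)[C@@H]([C@H]1O)[C@H](OC)[C@@H]1O[C@@H]12 | target

**Step count and risks**

Total step count: 13. Longest linear sequence: 13 steps (from 1 and 2 to 25); 12 and 22 are bought and enter in steps 7 and 12.

Steps most likely to fail:

Step 6. Under methoxide the carbamate nitrogen may be expelled from C3a (retro-aza-Michael) with aromatisation of the ring, or methoxide may open the epoxide at C7 and scramble the position of the enol ether. The fallback leaves the route at enone 9 and returns at α-ketol 14. Neutral Mukaiyama-type hydration of 9 (Mn(dpm)3 cat., PhSiH3, O2, i-PrOH, then P(OEt)3) should give the α-hydroxy ketone (3aS,6R,7aR)-6-hydroxyhexahydro-1,3-benzoxazole-2,5-dione F1, whose C6 configuration is of no consequence. TBSCl/imidazole should give the silyl ether (3aS,6R,7aR)-6-[(tert-butyldimethylsilyl)oxy]hexahydro-1,3-benzoxazole-2,5-dione F2. The cerium acetylide from 12 should add to the C5 ketone anti to the oxazolidinone to give (3aS,5S,6R,7aR)-6-[(tert-butyldimethylsilyl)oxy]-5-(3,3-diethoxyprop-1-yn-1-yl)-5-hydroxyhexahydro-1,3-benzoxazol-2(3H)-one F3. TBAF should give the diol (3aS,5S,6R,7aR)-5-(3,3-diethoxyprop-1-yn-1-yl)-5,6-dihydroxyhexahydro-1,3-benzoxazol-2(3H)-one F4, and Dess–Martin oxidation of its secondary alcohol should give 14.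

Step 9. The polyanion may aggregate so that the lactolate does not open or the aldol stalls, the C6 carbamate oxygen may be lost by β-elimination from the enolate, or facial control at C4 may be poor. The fallback sets out from 15 (isolated this time by stopping step 8 after the hydrogenation) and returns at 18. TESOTf/2,6-lutidine should give the tertiary silyl ether (3aS,5S,7aR)-5-[(1Z)-3,3-diethoxyprop-1-en-1-yl]-5-[(triethylsilyl)oxy]hexahydro-1,3-benzoxazole-2,6-dione F5. Oxalic acid on wet silica should release the free enal (2Z)-3-[(3aS,5S,7aR)-2,6-dioxo-5-[(triethylsilyl)oxy]octahydro-1,3-benzoxazol-5-yl]prop-2-enal F6. Soft enolisation with Cy2BCl/Et3N at −78 °C and boron-mediated intramolecular aldol addition through a closed six-membered transition state, without strong base, should give (1S,4R,5R,6R,7S)-7-amino-4,6-dihydroxy-1-[(triethylsilyl)oxy]bicyclo[3.3.1]non-2-en-9-one 6-O,7-N-cyclic carbamate F7. HF·pyridine should then give 18.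

Step 4. The oxidation may occur with allylic transposition (carbonyl at C7) or go on to over-oxidised products. The fallback sets out from 1 and returns at enone 9, bringing the C5 oxygen in with the diene. The same copper-catalysed Diels–Alder reaction with commercial (1E,3E)-buta-1,3-diene-1,4-diyl diacetate should give the all-cis adduct 3-{[(1S,2R,5R)-2,5-bis(acetyloxy)cyclohex-3-en-1-yl]carbonyl}-1,3-oxazolidin-2-one F8. LiOH/H2O2 should give (1S,2R,5R)-2,5-dihydroxycyclohex-3-ene-1-carboxylic acid F9. Curtius rearrangement with (PhO)2P(O)N3, closing onto the vicinal cis hydroxyl, should give (3aS,5R,7aR)-5-hydroxy-3a,4,5,7a-tetrahydro-1,3-benzoxazol-2(3H)-one F10, and MnO2 oxidation of its allylic alcohol should give 9.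

Further compounds
F1 | step 6 | (3aS,6R,7aR)-6-hydroxyhexahydro-1,3-benzoxazole-2,5-dione | N1[C@H]2CC(=O)[C@H](O)C[C@H]2OC1=O
F2 | step 6 | (3aS,6R,7aR)-6-[(tert-butyldimethylsilyl)oxy]hexahydro-1,3-benzoxazole-2,5-dione | N1[C@H]2CC(=O)[C@H](O[Si](C)(C)C(C)(C)C)C[C@H]2OC1=O
F3 | step 6 | (3aS,5S,6R,7aR)-6-[(tert-butyldimethylsilyl)oxy]-5-(3,3-diethoxyprop-1-yn-1-yl)-5-hydroxyhexahydro-1,3-benzoxazol-2(3H)-one | N1[C@H]2C[C@](O)(C#CC(OCC)OCC)[C@H](O[Si](C)(C)C(C)(C)C)C[C@H]2OC1=O
F4 | step 6 | (3aS,5S,6R,7aR)-5-(3,3-diethoxyprop-1-yn-1-yl)-5,6-dihydroxyhexahydro-1,3-benzoxazol-2(3H)-one | N1[C@H]2C[C@](O)(C#CC(OCC)OCC)[C@H](O)C[C@H]2OC1=O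
F5 | step 9 | (3aS,5S,7aR)-5-[(1Z)-3,3-diethoxyprop-1-en-1-yl]-5-[(triethylsilyl)oxy]hexahydro-1,3-benzoxazole-2,6-dione | N1[C@H]2C[C@](O[Si](CC)(CC)CC)(/C=C\C(OCC)OCC)C(=O)C[C@H]2OC1=O
F6 | step 9 | (2Z)-3-[(3aS,5S,7aR)-2,6-dioxo-5-[(triethylsilyl)oxy]octahydro-1,3-benzoxazol-5-yl]prop-2-enal | N1[C@H]2C[C@](O[Si](CC)(CC)CC)(/C=C\C=O)C(=O)C[C@H]2OC1=O
F7 | step 9 | (1S,4R,5R,6R,7S)-7-amino-4,6-dihydroxy-1-[(triethylsilyl)oxy]bicyclo[3.3.1]non-2-en-9-one 6-O,7-N-cyclic carbamate | N1[C@H]2C[C@@]3(O[Si](CC)(CC)CC)C(=O)[C@@H]([C@H]2OC1=O)[C@H](O)C=C3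
F8 | step 4 | 3-{[(1S,2R,5R)-2,5-bis(acetyloxy)cyclohex-3-en-1-yl]carbonyl}-1,3-oxazolidin-2-one | O=C(N1CCOC1=O)[C@H]2C[C@@H](OC(C)=O)C=C[C@H]2OC(C)=O
F9 | step 4 | (1S,2R,5R)-2,5-dihydroxycyclohex-3-ene-1-carboxylic acid | OC(=O)[C@H]1C[C@@H](O)C=C[C@H]1O
F10 | step 4 | (3aS,5R,7aR)-5-hydroxy-3a,4,5,7a-tetrahydro-1,3-benzoxazol-2(3H)-one | N1[C@H]2C[C@@H](O)C=C[C@H]2OC1=O
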